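## Structural features

The target is a trans-fused bicyclo[5.3.0]decane (daucane-type hydroazulene). A cyclopentane (C1, C7, C8, C9, C10) shares the C1–C7 bond with a cycloheptenone (C1–C7), and a 4-methoxybenzoate sits on the C2 oxygen. Five stereocentres lie next to each other, C6–C7–C1–C2 with C10 branching from C1. C7 is quaternary (methyl α), C1 carries H on the β face, C10 is a tertiary carbinol (OH α, isopropyl β), C6 is a secondary carbinol (OH α, cis to the C7 methyl) and C2 an allylic ester carbinol (O β); the descriptors are 1S,2S,6R,7S,10R. The seven-membered ring is oxygenated at C2, C5 and C6 and holds the C3=C4–C5=O enone. The fragile groups are the C5/C6 α-ketol (enediol shift, C6 epimerisation, glycol cleavage), the allylic ester at C2 (acid-labile) and the tertiary C10–OH, which becomes a retro-aldol liability whenever C2 is a ketone. The real difficulty is the quaternary C7 wedged between the C6 carbinol and the ring fusion, together with the trans fusion and the fully substituted C10. The key step exploits two facts: C8–C9–C10(OH)(iPr) is the trace of a ketone homoenolate, and with C2 at the ketone level C7 and C1 are the β- and α-carbons of a cycloheptenone. A three-carbon donor–acceptor unit can therefore be laid across C7/C1 to close the cyclopentane. The cis C5/C6 oxygens and the methyl groups on C4 and C7 map onto a seven-membered ring derived from a 2,5-dimethylfuran cycloadduct.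

## Logic of the disconnections

19 to 18: no skeletal bond is cut; the C5 carbonyl is taken back to an allylic alcohol. The α-ketol is the most fragile part, so it is revealed last under neutral conditions. The gain is an ordinary cis-diol at C5/C6. The forward step must choose the allylic C5–OH over the neopentyl C6–OH and the tertiary C10–OH without cleaving the glycol.

18 to 17: the two O–H bonds at C5/C6 are retraced to the C–O bonds of one isopropylidene acetal. One group then masks both hydroxyls through all basic and reducing steps. The forward hydrolysis must be mild enough for the allylic ester.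

17 to 15 + 16: the ester C(=O)–O bond is cut. The aroyl group would not survive hydride or strong base, so it arrives after the reduction. The forward step must acylate the secondary C2–OH and leave the tertiary C10–OH alone.

15 to 14: the C2–H bond is removed, carbinol to ketone. The ketone is what makes C7 and C1 reactive in the earlier bond formations, and one stereocentre disappears. The forward reduction must deliver hydride to the α face of C2, which is asked of the C10 hydroxyl.

14 to 13: the C3=C4 π bond is exchanged for a C4–O bond and a C3–H bond. The C4 oxygen is what remains of an oxygen bridge, so nothing extra has to be introduced. The forward β-elimination must remove the C4 oxygen and spare the other β-oxygen at C10.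

13 to 8 + 10 (through 12 and 11): C7–C8 and C1–C10 are cut. Both are polar bonds of the C2 ketone (β and α positions) and of a C10 carbonyl. The gain is the whole cyclopentane, six carbons and three stereocentres (C7, C1, C10) in one convergent operation. The forward step demands 1,4-addition to a β,β-disubstituted enone anti to O6, a regiodefined C1 enolate, and an aldol that ends trans-fused with the right C10 face.

8 to 7 to 6: the oxygen on C4 is reconnected to C7, so the C1=C7 enone and the C4 silyloxy group become the two ends of an opened ether bridge. The gain is large: 6 is meso, and the absolute configuration reduces to choosing one of two enantiotopic α-methylene groups. The forward steps need an enantioselective deprotonation and a ring opening that keeps the enol regiochemistry.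

6 to 5 to 4: the C5–O and C6–O bonds are cut back to an alkene. The exo face of the bicyclic alkene is the open one, so both oxygens enter cis to the bridge. Two stereocentres are removed; the forward step needs only exo selectivity.

4 to 1 + 2 (through 3): C1–C7 and C3–C4 are cut, a (4+3) retron. The seven-membered ring with both methyl-bearing carbons and the C2 carbonyl comes from two commercial compounds. The forward step needs an oxyallyl cation and removal of the two surplus bromines.

10 to 9: the two cyclopropane bonds from the carbinol carbon are cut. The ester is commercial and no selectivity is required.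

## Other disconnections considered

Alternative 1: The cut is C1–C2, so the seven-membered ring is closed last onto a preformed cyclopentene. In the forward step a Lewis acid activates the C2 aldehyde of the allylsilane aldehyde A2. The C1 terminus of its C1=C10–C9(SiMe3) unit attacks anti to silicon, the ring closes, and loss of silicon leaves C9=C10 in the bicyclic alcohol A1.
- In favour: C1 is set by a stereospecific, kinetically controlled event, and the C2 oxygen appears directly at the alcohol level. On both points this plan is the equal or the better of the chosen one, which needs a directed reduction for C2 and leans partly on equilibration for C1.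
- Against: A2 must already hold the quaternary C7, a configurationally defined C9 silane and a five-carbon oxygenated chain, so most of the stereochemical work moves into a long linear preparation. Seven-membered closure carries an entropic cost, and the C2 configuration rests on a transition-state preference that is hard to predict. After A1, C10 must still be hydrated with Markovnikov regiochemistry on the α face, C5 oxidised, and C3=C4 introduced by desaturation of a C5 ketone that can also enolise towards C6.
- Comparison: the chosen plan obtains the oxygenated seven-membered ring in five steps and builds C10 at its final oxidation level during ring formation. Both plans use known polar chemistry. The alternative should be clearly longer before its key step and somewhat longer after it.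

Alternative 2: The cut is the biosynthetic one, C6–C7 and C1–C10. A class I sesquiterpene cyclase would ionise (2E,6E)-farnesyl diphosphate A3 (the carbon losing diphosphate becomes C6) and close both rings. After a 1,2-hydride shift from C10 it would capture water at C10 to give the daucene-type alcohol A4.
- In favour: one aqueous operation from an achiral C15 precursor would deliver both rings, the quaternary C7, the trans fusion and the C10 carbinol. In skeletal step economy and in control of C1/C7/C10 this is better than the chosen plan.
- Against: it needs a cyclase with exactly this product profile and absolute sense, in expressible and scalable form. A4 has no oxygen at C2, C5 or C6, and its alkene is C4=C5, not C3=C4. C6 is allylic and within reach, but C2 is an unactivated methylene beside the ring fusion.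
- Comparison: the alternative wins on ring construction and loses on oxygenation. In the chosen plan every oxygen enters as a functional group of a building block (oxyallyl carbonyl for C2, alkene dihydroxylation for C5/C6, homoenolate carbonyl for C10). The cationic cascade cannot be tuned by the chemist, and the step count beyond A4 is open-ended.

Alternative 3: The cut is C1–C7 across a cyclodecane. A chiral primary amine would condense with the C10 ketone of the ten-membered enedione A5, and the C1 enamine would add across the ring to C7 of the C5 enone, giving the hydroazulenedione A6.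
- In favour: the step is catalytic and enantioselective and would create the quaternary centre, the ring fusion and both rings at once. It leaves a ketone at C5 exactly where the target needs one, which is equal or better than the late oxidation of the chosen plan, and a C10 ketone ready for isopropyl addition.
- Against: A5 is a medium ring whose preparation is a problem of its own. Cis or trans fusion depends on the macrocycle conformation. A6 lacks the C2 and C6 oxygens; hydroxylation at C6 must compete with C4, and C2 is reachable only by desaturating towards C1 and further steps. The isopropyl nucleophile must also distinguish C10 from C5 and pick the right face.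
- Comparison: the alternative is shorter to the bare bicycle and carries its own asymmetric catalysis. The chosen plan is longer in ring construction but has every heteroatom in place when the rings are complete, which should make its endgame shorter and more predictable.

Key step: step 7

**Remarks on the chemistry**

- Locants C1–C10 are those of the target throughout, except that compounds 3–7 are named with bicyclo[3.2.1]octane numbering. α is the face carrying the C7 methyl group, β the face carrying H-1.
- The configurations of 8, 13 and 19 were compared centre by centre (C4–C7, C1, C10) and are mutually consistent; no structural correction was needed.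
- Assumption: the three-carbon partner is used as free 1-isopropylcyclopropan-1-ol (10), not its trimethylsilyl ether. Diethylzinc opens cyclopropanols to ketone homoenolates, whereas zinc halides tend to isomerise simple 1-alkyl-1-silyloxycyclopropanes. Skeleton, bonds formed and product are unchanged, and one silylation step is saved.
- Assumption: the (S,S)-amide is written for step 4. Its sense of induction on this 1,5-dimethyl substrate is assumed by analogy with the unsubstituted oxabicyclic ketones and must be confirmed; the (R,R)-amine is equally available.
- Correction to the stereochemical reasoning: C1 and C10 are coupled, so epimerising C1 after a chelated cis-closure would give the C10 epimer. The plan therefore relies on reversibility of the C1–C10 bond (see step 7).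

**Steps**

Step 1
Reactants: 1 1,1,3,3-tetrabromoacetone; 2 2,5-dimethylfuran
Product: 4 1,5-dimethyl-8-oxabicyclo[3.2.1]oct-6-en-3-one (meso), via dibromo cycloadduct 3 (not isolated)
Conditions: Zn–Ag couple, THF, −10 °C → rt; then Zn–Cu couple, NH4Cl, MeOH, rt
Reagents that add atoms: none
Why: Oxyallyl cation (4+3) cycloaddition: zinc reduces 1 to the 1,3-dibromo-2-oxyallyl species, which adds across C2/C5 of the electron-rich furan 2 to give 3; Zn–Cu/NH4Cl then removes both α-bromines, and the bridge fixes the cis relation of the two methyl-bearing bridgeheads in meso 4.

Step 2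
Reactants: 4 1,5-dimethyl-8-oxabicyclo[3.2.1]oct-6-en-3-one
Product: 5 6-exo,7-exo-dihydroxy-1,5-dimethyl-8-oxabicyclo[3.2.1]octan-3-one (meso)
Conditions: K2OsO4·2H2O (cat.), NMO, acetone/H2O, rt
Reagents that add atoms: 4-methylmorpholine N-oxide, C[N+]1([O-])CCOCC1; water, O (both through the osmium catalyst)
Why: Upjohn dihydroxylation; osmium adds from the exo face, syn to the one-atom oxygen bridge and away from the three-carbon ketone bridge, so both new hydroxyls (C5 and C6 of the target) are cis to the bridging oxygen and 5 stays meso.

Step 3
Reactants: 5 meso exo-diol
Product: 6 6-exo,7-exo-(isopropylidenedioxy)-1,5-dimethyl-8-oxabicyclo[3.2.1]octan-3-one (meso)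
Conditions: 2,2-dimethoxypropane, PPTS (cat.), acetone, rt
Reagents that add atoms: 2,2-dimethoxypropane, COC(C)(C)OC
Why: Acid-catalysed transacetalisation of the cis-1,2-diol to the five-membered isopropylidene acetal; no stereocentre is touched and the ketone stays free.

Step 4
Reactants: 6 meso acetonide ketone
Product: 7 6-exo,7-exo-(isopropylidenedioxy)-1,5-dimethyl-3-(trimethylsilyloxy)-8-oxabicyclo[3.2.1]oct-2-ene (single enantiomer; enol double bond towards the bridgehead that becomes C7)
Conditions: (S,S)-bis(1-phenylethyl)amine, n-BuLi, LiCl, TMSCl (in situ), THF, −100 → −78 °C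
Reagents that add atoms: chlorotrimethylsilane, C[Si](C)(C)Cl
Why: Enantiotopic-group-selective deprotonation of a meso ketone by a C2-symmetric chiral lithium amide with in situ silyl trapping (kinetic control, no enolate equilibration); choosing one of the two α-methylenes fixes the absolute configuration of every stereocentre carried forward and marks which bridgehead C–O bond will break.

Step 5
Reactants: 7 enantioenriched bicyclic enol silane
Product: 8 (4S,5R,6R)-cycloheptenone: C2 ketone, C1=C7 alkene with methyl on C7, 5α,6α-isopropylidenedioxy, 4β-methyl, 4α-trimethylsilyloxy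
Conditions: TMSOTf (10 mol%), 2,6-di-tert-butylpyridine (cat.), CH2Cl2, −78 → −40 °C; Et3N quench
Reagents that add atoms: none
Why: Silyl-triflate-catalysed opening of the oxygen bridge: silylation of the bridging oxygen lets the enol ether expel the allylic, tertiary C7–O bond (vinylogous β-elimination), and the silylated enone returns TMS+ to triflate, so the net change is an isomerisation to the C1=C7 enone with the C4 oxygen silylated; C4, C5 and C6 are not involved.

Step 6
Reactants: 9 methyl isobutyrate
Product: 10 1-isopropylcyclopropan-1-ol
Conditions: EtMgBr (2.4 equiv), Ti(OiPr)4 (20 mol%), Et2O, 0 °C → rt; cold dilute H2SO4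
Reagents that add atoms: ethylmagnesium bromide, CC[Mg]Br
Why: Kulinkovich reaction: the titanacyclopropane formed from EtMgBr and catalytic Ti(OiPr)4 acts as a 1,2-dicarbanion towards the ester carbonyl; the product has no stereocentre.

Step 7
Reactants: 8 (4S,5R,6R)-cycloheptenone; 10 1-isopropylcyclopropan-1-ol
Product: 13 (1R,4S,5R,6R,7S,10R) trans-fused hydroazulenone (C2 ketone; C10 carbinol with OH α and isopropyl β; H-1 β; 7α-methyl; C4 OTMS; C5/C6 acetonide), via zinc homoenolate 11 (not isolated), via enol silane 12 (not isolated)
Conditions: 10 (3 equiv), Et2Zn (1.5 equiv), THF, 0 °C → rt; then 8, CuBr·SMe2 (20 mol%), TMSCl, DMPU, −20 °C → rt; cold NaHCO3 wash, concentrate; t-BuOK (1.05 equiv), THF, −78 → −40 °C; AcOH, −78 °C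
Reagents that add atoms: none
Why: Diethylzinc converts two equivalents of 10 into the zinc bis(cyclopropoxide), which opens by strain-driven C–C cleavage to the ethyl-free ketone homoenolate 11; transmetalation to copper and TMSCl/DMPU-assisted 1,4-addition to 8 forms C7–C8 and traps the enolate regiospecifically as the C1=C2 enol silane 12. The closest known reaction type is the copper-catalysed, chlorosilane-accelerated conjugate addition of zinc homoenolates to enones followed by aldol cyclisation of the 1,6-dicarbonyl adduct. C7 is set by the substrate: the copper reagent attacks anti to the allylic C6 oxygen and to the α-fused dioxolane, so C8 enters on the β face and the methyl group ends α, cis to O6. tert-Butoxide then attacks silicon of the enol ether (the tertiary C4 silyl ether is far slower) and releases the C1 potassium enolate without proton transfer, so C3 and the side-chain α-positions are never enolised. The cyclopentane closes by a 5-(enolexo)-exo-trig aldol addition of C1 to the C10 ketone, with the cation bridging O2 and O10 so that the new hydroxyl lies syn to C2 and the isopropyl group anti. Under that constraint the trans-fused aldolate keeps isopropyl away from both C2 and the angular methyl, whereas a cis-fused chelate would press it against the methyl; the trans isomer (H-1 β, OH-10 α) should therefore be favoured among chelated pathways and at equilibrium through retro-aldol/aldol exchange before the cold quench. Epimerising C1 alone would turn a cis-fused chelate into the C10 epimer, so reversibility of the C1–C10 bond, not enolisation, is relied on, and after protonation the C10–OH···O=C2 hydrogen bond holds 13. The step needs 1,4- over 1,2-addition (copper with TMSCl), homoenolate over ethyl transfer (2:1 alcohol-to-zinc stoichiometry) and survival of the β-silyloxy group at C4 (no excess base, low temperature).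

Step 8
Reactants: 13 trans-fused hydroazulenone
Product: 14 (1R,5S,6R,7S,10R) enone: C2 ketone, C3=C4 with methyl on C4, C5/C6 acetonide, C10–OH
Conditions: DBU (2 equiv), CH2Cl2, 0 °C → rt
Reagents that add atoms: none
Why: E1cB elimination of a β-silyloxy ketone: DBU enolises towards the unhindered C3 methylene and silanolate leaves from C4 to give the conjugated C3=C4 enone; C1–H is shielded by two fully substituted neighbours and the amidine is too weak to form the C10 alkoxide needed for retro-aldol, so the other β-oxygen should stay.

Step 9
Reactants: 14 enone
Product: 15 (1S,2S,5S,6R,7S,10R) allylic alcohol: 2β-OH, C3=C4, C5/C6 acetonide, C10–OH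
Conditions: Me4NBH(OAc)3, MeCN/AcOH (1:1), −30 → 0 °C; aq. Rochelle salt
Reagents that add atoms: none
Why: Hydroxyl-directed (Evans–Saksena) reduction: the C10 hydroxyl exchanges onto boron and delivers hydride intramolecularly to the α face of the C2 carbonyl through a six-membered transition state, placing the new C2 oxygen β (anti to O10, cis to H-1) with 1,2-reduction only.

Step 10
Reactants: 15 allylic alcohol; 16 4-methoxybenzoyl chloride
Product: 17 (1S,2S,5S,6R,7S,10R) 2-O-(4-methoxybenzoyl) acetonide
Conditions: Et3N, DMAP (cat.), CH2Cl2, 0 °C → rt
Reagents that add atoms: none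
Why: DMAP-catalysed acylation: the secondary allylic C2–OH reacts while the tertiary C10–OH does not; no stereocentre is involved.

Step 11
Reactants: 17 anisoate acetonide
Product: 18 (1S,2S,5S,6R,7S,10R) 5α,6α,10α-triol 2-(4-methoxybenzoate)
Conditions: AcOH/H2O (4:1), 40 °C
Reagents that add atoms: none
Why: Acid hydrolysis of the isopropylidene acetal to the cis-5,6-diol; dilute acetic acid at mild temperature should spare the allylic 4-methoxybenzoate and the tertiary alcohol.

Step 12
Reactants: 18 triol ester
Product: 19 (1S,2S,6R,7S,10R) target (CNP0299970.1)
Conditions: activated MnO2 (excess), CH2Cl2, rt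
Reagents that add atoms: none
Why: Chemoselective allylic oxidation with manganese dioxide: only the C5 hydroxyl is allylic, the C6 hydroxyl is saturated and neopentylic and the C10 hydroxyl is tertiary; the neutral heterogeneous conditions should leave the C6 configuration of the new α-ketol untouched.

**Compound list**

1 | 1,1,3,3-tetrabromoacetone | O=C(C(Br)Br)C(Br)Br | starting material
2 | 2,5-dimethylfuran | Cc1ccc(C)o1 | starting material
3 | 2,4-dibromo-1,5-dimethyl-8-oxabicyclo[3.2.1]oct-6-en-3-one (mixture of bromine epimers, drawn without those descriptors) | O=C1C(Br)[C@@]2(C)O[C@@](C)(C1Br)C=C2 | intermediate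
4 | 1,5-dimethyl-8-oxabicyclo[3.2.1]oct-6-en-3-one (meso) | O=C1C[C@@]2(C)O[C@@](C)(C1)C=C2 | intermediate
5 | 6-exo,7-exo-dihydroxy-1,5-dimethyl-8-oxabicyclo[3.2.1]octan-3-one (meso) | O=C1C[C@@]2(C)O[C@@](C)(C1)[C@H](O)[C@@H]2O | intermediate
6 | 6-exo,7-exo-(isopropylidenedioxy)-1,5-dimethyl-8-oxabicyclo[3.2.1]octan-3-one (meso) | O=C1C[C@@]2(C)O[C@@](C)(C1)[C@@H]3OC(C)(C)O[C@H]23 | intermediate
7 | 6-exo,7-exo-(isopropylidenedioxy)-1,5-dimethyl-3-(trimethylsilyloxy)-8-oxabicyclo[3.2.1]oct-2-ene, single enantiomer | C[Si](C)(C)OC1=C[C@@]2(C)O[C@@](C)(C1)[C@@H]3OC(C)(C)O[C@H]23 | intermediate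
8 | (4S,5R,6R)-cycloheptenone: C2 ketone, C1=C7, 7-methyl, 5α,6α-isopropylidenedioxy, 4β-methyl, 4α-OTMS | O=C1C=C(C)[C@H]2OC(C)(C)O[C@H]2[C@@](C)(O[Si](C)(C)C)C1 | intermediate
9 | methyl isobutyrate | COC(=O)C(C)C | starting material
10 | 1-isopropylcyclopropan-1-ol | CC(C)C1(O)CC1 | intermediate
11 | bis(4-methyl-3-oxopentyl)zinc (zinc homoenolate) | CC(C)C(=O)CC[Zn]CCC(=O)C(C)C | intermediate
12 | (4S,5R,6R,7S) enol silane: C1=C2–OTMS, 7α-methyl, 7β-(4-methyl-3-oxopentyl), C4 OTMS, C5/C6 acetonide | C[Si](C)(C)OC1=C[C@](C)(CCC(=O)C(C)C)[C@H]2OC(C)(C)O[C@H]2[C@@](C)(O[Si](C)(C)C)C1 | intermediate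
13 | (1R,4S,5R,6R,7S,10R) trans-fused hydroazulenone: C2 ketone, 10α-OH, 10β-isopropyl, H-1 β, 7α-methyl, C4 OTMS, C5/C6 acetonide | O=C1C[C@](C)(O[Si](C)(C)C)[C@@H]3OC(C)(C)O[C@@H]3[C@@]2(C)CC[C@@](O)(C(C)C)[C@H]12 | intermediate
14 | (1R,5S,6R,7S,10R) enone: C2 ketone, C3=C4(Me), C5/C6 acetonide, 10α-OH | O=C1C=C(C)[C@@H]3OC(C)(C)O[C@@H]3[C@@]2(C)CC[C@@](O)(C(C)C)[C@H]12 | intermediate
15 | (1S,2S,5S,6R,7S,10R) allylic alcohol: 2β-OH, C3=C4(Me), C5/C6 acetonide, 10α-OH | O[C@H]1C=C(C)[C@@H]3OC(C)(C)O[C@@H]3[C@@]2(C)CC[C@@](O)(C(C)C)[C@H]12 | intermediate
16 | 4-methoxybenzoyl chloride | COc1ccc(C(Cl)=O)cc1 | starting material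
17 | (1S,2S,5S,6R,7S,10R) 2β-(4-methoxybenzoyloxy) acetonide | COc1ccc(C(=O)O[C@H]2C=C(C)[C@@H]4OC(C)(C)O[C@@H]4[C@@]3(C)CC[C@@](O)(C(C)C)[C@H]23)cc1 | intermediate
18 | (1S,2S,5S,6R,7S,10R) 5α,6α,10α-triol 2-(4-methoxybenzoate) | COc1ccc(C(=O)O[C@H]2C=C(C)[C@H](O)[C@H](O)[C@@]3(C)CC[C@@](O)(C(C)C)[C@H]23)cc1 | intermediate
19 | (1S,2S,6R,7S,10R)-6,10-dihydroxy-10-isopropyl-4,7-dimethyl-5-oxo-bicyclo[5.3.0]dec-3-en-2-yl 4-methoxybenzoate (target locants) | COc1ccc(C(=O)O[C@H]2C=C(C)C(=O)[C@H](O)[C@@]3(C)CC[C@@](O)(C(C)C)[C@H]23)cc1 | target

**Step count and risks**

Total: 12 steps. Longest linear sequence: 11 steps (steps 1–5 and 7–12); step 6 is a one-step side branch.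

Step 7 (key step). Most likely failures are a sluggish transfer of the ketone homoenolate to the hindered β,β-disubstituted enone (with silylation of the zinc cyclopropoxide or protonation of the homoenolate winning), and stereochemical leakage at the aldol stage (cis fusion or the wrong C10 face, with loss of the C4 silyloxy group if the enolate is warmed). Fallback, from 8 back to 13:
- Copper-catalysed, TMSCl-assisted addition of (4-methylpent-3-en-1-yl)magnesium bromide, the most dependable route to a quaternary β-carbon, should give the homoprenyl enol silane F1.
- Buffered hydrolysis gives the homoprenyl ketone F2.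
- Buffered mCPBA epoxidation of the trisubstituted alkene gives the epoxy ketone F3 (either epoxide epimer serves).
- Lewis-acid Meinwald rearrangement with hydride shift gives the 1,6-diketone F4.
- Reversible base-mediated aldol (catalytic t-BuOK, t-BuOH/THF, 0 °C) closes C1–C10, the only enolate/carbonyl pairing that gives an unstrained ring, and rejoins the route at 13.

Step 4. The bridgehead methyl groups crowd the α-protons, so discrimination between the enantiotopic methylenes may be poor, and the sense of induction is assumed. Fallback, from 6 back to 8: LDA/TMSCl gives the racemate, i.e. 7 together with the mirror-image enol silane F5. The ring opening of step 5 then gives 8 with the mirror-image enone F6, and the two are separated by preparative chromatography on a chiral stationary phase before the convergent step.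

Step 8. Retro-aldol fragmentation of C1–C10 or loss of the C10 oxygen may compete with loss of silanolate from C4. Fallback, from 13 back to 14: 1-(trimethylsilyl)imidazole silylates the C10 hydroxyl to give the bis-silyl ether F7, which has no free hydroxyl for retro-aldol. Base-induced elimination at C4 then gives the C10-silyloxy enone F8, and K2CO3/MeOH removes the remaining silyl group to reach 14.

Step 9. The tertiary hydroxyl may exchange onto boron too slowly, giving slow or undirected reduction and poor facial selectivity. Fallback, from 14 to 17 (bypassing 15): Luche reduction should deliver hydride from the less hindered β face to give the 2-epi alcohol F9. A Mitsunobu reaction with 4-methoxybenzoic acid (PPh3, DIAD) then inverts C2 and installs the ester in one step.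

Step 12. Over-oxidation, cleavage of the C5–C6 glycol, or isomerisation of the α-ketol may occur. Fallback, from 18 back to 19:
- TESOTf/2,6-lutidine gives the tris(triethylsilyl) ether F10.
- PPTS/MeOH frees only the least hindered, allylic C5 hydroxyl to give the C5 alcohol F11.
- Dess–Martin oxidation gives the silyl-protected ketone F12.
- HF·pyridine removes both remaining silyl groups to give 19.

## Further compounds

F1 | step 7 | homoprenyl enol silane (C1=C2–OTMS, 7α-methyl, 7β-(4-methylpent-3-enyl), C4 OTMS, C5/C6 acetonide) | C[Si](C)(C)OC1=C[C@](C)(CCC=C(C)C)[C@H]2OC(C)(C)O[C@H]2[C@@](C)(O[Si](C)(C)C)C1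
F2 | step 7 | homoprenyl ketone (C2 ketone, 7β-(4-methylpent-3-enyl)) | O=C1C[C@](C)(CCC=C(C)C)[C@H]2OC(C)(C)O[C@H]2[C@@](C)(O[Si](C)(C)C)C1
F3 | step 7 | epoxy ketone (both epimers at the epoxide carbon) | O=C1C[C@](C)(CCC2OC2(C)C)[C@H]3OC(C)(C)O[C@H]3[C@@](C)(O[Si](C)(C)C)C1
F4 | step 7 | 1,6-diketone (C2 and C10 ketones, C4 OTMS, C5/C6 acetonide) | O=C1C[C@](C)(CCC(=O)C(C)C)[C@H]2OC(C)(C)O[C@H]2[C@@](C)(O[Si](C)(C)C)C1
F5 | step 4 | mirror-image enol silane (enantiomer of 7) | C[Si](C)(C)OC1=C[C@]2(C)O[C@](C)(C1)[C@H]3OC(C)(C)O[C@@H]23
F6 | step 4 | mirror-image enone (enantiomer of 8) | O=C1C=C(C)[C@@H]2OC(C)(C)O[C@@H]2[C@](C)(O[Si](C)(C)C)C1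
F7 | step 8 | bis-silyl ether (13 with C10–OTMS) | O=C1C[C@](C)(O[Si](C)(C)C)[C@@H]3OC(C)(C)O[C@@H]3[C@@]2(C)CC[C@@](O[Si](C)(C)C)(C(C)C)[C@H]12
F8 | step 8 | C10-silyloxy enone (14 with C10–OTMS) | O=C1C=C(C)[C@@H]3OC(C)(C)O[C@@H]3[C@@]2(C)CC[C@@](O[Si](C)(C)C)(C(C)C)[C@H]12
F9 | step 9 | 2-epi alcohol (2α-OH epimer of 15) | O[C@@H]1C=C(C)[C@@H]3OC(C)(C)O[C@@H]3[C@@]2(C)CC[C@@](O)(C(C)C)[C@H]12
F10 | step 12 | tris(triethylsilyl) ether of 18 | COc1ccc(C(=O)O[C@H]2C=C(C)[C@H](O[Si](CC)(CC)CC)[C@H](O[Si](CC)(CC)CC)[C@@]3(C)CC[C@@](O[Si](CC)(CC)CC)(C(C)C)[C@H]23)cc1
F11 | step 12 | C5 alcohol with C6 and C10 triethylsilyl ethers | COc1ccc(C(=O)O[C@H]2C=C(C)[C@H](O)[C@H](O[Si](CC)(CC)CC)[C@@]3(C)CC[C@@](O[Si](CC)(CC)CC)(C(C)C)[C@H]23)cc1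
F12 | step 12 | silyl-protected ketone (C5 ketone, C6 and C10 triethylsilyl ethers) | COc1ccc(C(=O)O[C@H]2C=C(C)C(=O)[C@H](O[Si](CC)(CC)CC)[C@@]3(C)CC[C@@](O[Si](CC)(CC)CC)(C(C)C)[C@H]23)cc1
A1 | alternative 1 | trans-fused bicyclic alcohol (C2 carbinol, C9=C10 with isopropyl, C5 PMB ether, C6 TBS ether) | O[C@H]1CC(C)C(OCc3ccc(OC)cc3)[C@H](O[Si](C)(C)C(C)(C)C)[C@@]2(C)CC=C(C(C)C)[C@H]12
A2 | alternative 1 | allylsilane aldehyde (C2 aldehyde, C1=C10 cyclopentene, 9β-trimethylsilyl) | O=CCC(C)C(OCc1ccc(OC)cc1)[C@H](O[Si](C)(C)C(C)(C)C)[C@@]2(C)C[C@@H]([Si](C)(C)C)C(C(C)C)=C2
A3 | alternative 2 | (2E,6E)-farnesyl diphosphate | CC(C)=CCC/C(C)=C/CC/C(C)=C/COP(=O)(O)OP(=O)(O)O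
A4 | alternative 2 | daucene-type alcohol (C10 carbinol, C4=C5) | C1CC(C)=CC[C@@]2(C)CC[C@@](O)(C(C)C)[C@H]12
A5 | alternative 3 | (E)-3,10-dimethylcyclodec-2-ene-1,6-dione (ten-membered enedione) | O=C1CC/C(C)=C/C(=O)C(C)CCC1
A6 | alternative 3 | trans-fused hydroazulenedione (C5 and C10 ketones, C4 epimers) | C1CC(C)C(=O)C[C@@]2(C)CCC(=O)[C@H]12
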